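The pitfall in alpha is to count its hot stretch as a gain that the flask keeps to the end.

    target ⇌ isomer of the product (K1 = 0.819, k1 = 3.84 × 10⁻⁵ /s, Ea1 = 116 kJ/mol, ΔH1 = −32.0 kJ/mol)
    substrate + coupling partner ⇌ adduct, settled at all times (K2 = 14 /M, ΔH2 = −39.0 kJ/mol)
    adduct → target (k3 = 0.00161 /s, Ea3 = 88.0 kJ/mol)
    2 coupling partner → homo dimer (k4 = 9.05 × 10⁻⁵ /M/s, Ea4 = 92.0 kJ/mol)
    (constants at 70 °C)

the same everywhere: substrate 1.5 M; coupling partner 1.30 equiv; time 2.5 d

| run | remark | temperature |
|---|---|---|
| alpha | at 100 °C until 40 h, from then on at 70 °C |  |
| beta |  | 70 °C |
| theta |  | 100 °C |

- where a step has two of a species, its rate is k times that concentration squared, and two are used at each turn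
- the constants hold at 70 °C; other temperatures follow from the activation energies and enthalpies

* the flask with the highest amount of target, in percent of the substrate charged ("all alike" if they lie within 1.5 percentage points) (alpha / beta / theta / all alike)
* final target, as a percentage of the substrate charged, in alpha
* final target, as a percentage of the substrate charged, in beta
* final target, as a percentage of the substrate charged, in theta

Target and isomer of the product trade places through step 1, and K is isomer over target at balance. The part of the coupled substrate standing as target at balance is therefore the reciprocal of one plus K. An even K of one is the zero of this scale and gives half. At 70 °C, 0.819 lies just below that zero, which gives 55.0 %. Step 1 gives off heat, so K at 100 °C is smaller, 0.332, and the balance share of target there is 75.1 %.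

Which balance alpha shows turns on two times. One is the relaxation half-life of the pair at 70 °C, both directions together, 2.26 h. The other is the stretch alpha spends at that temperature, 20.0 h. Because the stretch holds 8.85 half-lives, alpha should fall back to the cool balance. Beta has longer still at that temperature, and theta has the same 2.5 d in a hotter bath. This reckoning takes the substrate, the limiting reagent at 1.30 equiv of partner, as coupled in full. It then gives 55.0 % for alpha and beta and 75.1 % for theta.

The forecast agrees, to rounding: 55 % for alpha, 55 % for beta, 75 % for theta, and so theta highest. It holds that the cool stretch “erases its 100 °C advantage and it ends level with beta”.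

Theta ends highest at 75.1 %, with alpha at 55.0 % and beta at 55.0 %. At 1.67 d, when its bath changed, alpha held 75.1 % target, the balance share 75.1 %, and it ended at 55.0 %. Coupling in full does not hold in a neighbour of theta charged with 0.520 equiv of partner. There the partner falls to 0 % and 48 % of the substrate stays uncoupled. The balance share applied to the coupled 52.0 % gives 39.1 %, and that flask holds 38.9 % target.

The numbers are made up; what happens was integrated by code.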